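## Analysis of the target

- The target (25) is a bicyclo[3.2.1]octane-7,8-dione. Skeleton numbering used throughout: C1 is the bridgehead carrying the 2-methylpropanoyl group, C2 the gem-dimethyl carbon, C3 the prenyl-bearing methine, C4 the methylene, C5 the prenyl-bearing bridgehead, C6 the tertiary carbinol, C7 the ketone of the two-carbon bridge, C8 the one-carbon bridge ketone, C9 the 2-methylpropanoyl carbonyl carbon and C10 the carbonyl carbon of the (Z)-4-hydroxy-4-methylpent-2-enoyl group.
- There are four stereocentres, (1R,3R,5S,6S). The two bridgeheads are tied together by the bicycle. The C3 prenyl group is equatorial on the chair-shaped ring C1–C2–C3–C4–C5–C8, so the C3 hydrogen points towards the C6–C7 bridge. At C6 the hydroxyl is endo (towards C2–C4) and the acyl group exo (towards C8).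
- C1, C5 and C6 are contiguous fully substituted carbons. C1 carries three acyl carbons (C7, C8, C9) and no hydrogen, so this unit cannot protect itself by enolisation and is an acyl donor towards hard nucleophiles (retro-Claisen cleavage).
- Further sensitive groups are the tertiary α-ketol at C6 between C7 and C10 (acyl shift, retro-aldol), the Z-enone with a γ-hydroxyl (Z-to-E isomerisation, lactol closure) and two acid-sensitive trisubstituted alkenes.
- The difficulty is to build the crowded C1 centre in the right relationship to C3 and C5, and to bring in C6 with its oxygen endo.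
- The strategy rests on one feature: C1 is the central carbon of the 1,3-diketone C8–C1–C9 and stands 1,3 to C7. The bond C1–C7 is therefore a Claisen-type bond that the C1/C9 enolate can make to an acyl carbon hanging from C5, closing the five-membered ring C1–C8–C5–C6–C7. If C6 arrives already oxygenated, the last C–C bond at C6 can be made from the open exo face.

## Retrosynthetic reasoning

**Side-chain oxidation state and protecting groups.** 25 comes from its bis(triethylsilyl) ether 24 by desilylation; no skeletal bond is cut. The Z-enone of 24 is traced to the ynone 23, since a cis alkene conjugated to a ketone is most safely made last by syn semireduction of an alkyne. 23 is the oxidation product of the propargylic alcohol 22. The forward steps must be mild: no base or nucleophile may meet the C1 tricarbonyl unit.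

**C6–C10.** Cutting this bond in 22 gives the C6 enolate of the bicyclic silyloxy diketone 18 and the ynal 21 (made from 19 via its silyl ether 20). This is preferred to adding an acyl-anion equivalent to a C6 ketone: in 18 only C6 carries an accessible acidic hydrogen next to a ring ketone, so the site is unambiguous. The electrophile must also enter from the exo face, which leaves the oxygen endo as required.

**C1–C7 (key disconnection).** Cutting C1–C7 in 18 opens the five-membered ring and gives a cyclohexane β-diketone with an axial CH(OSiEt3)–C(=O)X arm on C5: the methyl ester 15, its acid 16 and the acid chloride 17. The other bonds at C1 are worse places to cut: C1–C9 would need acylation of a bridgehead that cannot enolise, and C1–C8 would open both rings. The acyl carbon must be more activated than an ester and its leaving group must not be able to return. The nucleophile is a stabilised diketonate and the product, lacking a hydrogen on C1, is itself an acyl donor, so an alkoxide released in the flask would reverse the closure. Hence 15 is hydrolysed to 16 and closed through 17.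

**C1–C9 and the second methyl on C2.** The 2-methylpropanoyl group of 15 is removed as 13 (aldol 14, then oxidation), leaving the C8=C1 silyl enol ether 12. Conjugate methylation of the enone 11 gives exactly this enol ether. One operation therefore completes the gem-dimethyl carbon C2 and delivers the C1 nucleophile regiospecifically, with no base that could also remove the C6 hydrogen.

**C5–C6 and C5–prenyl.** In 11 the quaternary C5 is α′ to the enone carbonyl C8. The arm is disconnected first (aldol of the α′-enolate of 8 with 9), the prenyl group second (alkylation of 6 with 7). The order matters: the group introduced last enters trans to the C3 prenyl group, and it is the arm that must be trans to it (axial, on the side of the C3 hydrogen) to reach C1 later.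

**First methyl on C2.** 6 is the β-methyl homologue of enone 4, made by conjugate methylation to silyl enol ether 5 and re-oxidation. This costs two steps but uses the one position of 4 that is certain to react.

**The ring and C3.** 4 is disconnected at C3–C4 and C1–C2 into 1 and 2: a catalytic asymmetric Michael addition through 3, then aldol condensation. This sets the absolute configuration, with the C3 prenyl group already present in 1. A chiral-pool start would need more steps to reach the same substitution pattern.

## Alternatives that were turned down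

**Alternative 1:** The six-membered ring is opened at C1–C2, leading back to the achiral gem-diprenyl cyclopentenetrione cohulupone A1, whose two prenyl groups on C5 are enantiotopic.
- Forward step: an electrophilic phenylselenium source under chiral Lewis-base catalysis forms a seleniranium ion on one prenyl alkene. The enol carbon C1 opens it at the more substituted carbon C2, giving the bicyclic selenide A2 with C1, C3 and C5 set at once.
- For it: A1 is very short to make, and one catalytic step would build the bicycle and its absolute configuration. On step economy this is clearly stronger than the chosen route.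
- Against it: the nucleophile is an ambident enol, and attack through oxygen to a cyclic ether is the normal outcome for prenylated 1,3-dicarbonyl compounds; it does not have to create a triacyl quaternary carbon. The catalyst must also distinguish two prenyl groups far from any directing group. Selenium on C3 must then be exchanged for prenyl with retention (radical allylation, then cross-metathesis). Finally, an acyl-anion equivalent would have to add to the C6 ketone in the presence of three other ketones, all prone to retro-Claisen cleavage.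
- In its place the chosen route offers a C3 prenyl group and a C6 oxygen present before ring closure, C- over O-acylation enforced by conformation, and a C6–C10 bond made by enolate chemistry at the only enolisable position.

**Alternative 2:** The bicycle is cut at C4–C5 and at the C3–allyl bond, leading to the bromotrione A3, which carries a reverse-prenyl group on quaternary C1.
- Forward step: the C5 radical generated from A3 adds to the terminal alkene carbon C4 (six-membered ring), and the C3 radical is captured by an allylstannane to give the allyl trione A4.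
- For it: radical conditions are neutral and spare the base-labile tricarbonyl unit, and two C–C bonds form in one step. In avoiding carbanion chemistry at the bridged polyketone it is as strong as or stronger than the chosen route. Attack at C4 is helped because the internal carbon C3 is neopentyl.
- Against it: the absolute configuration rests on the quaternary C1 of A3, which would come from a [3,3] shift of an O-prenyl enol ether, a reaction with no dependable asymmetric version on such triones. The C5 radical can be reduced or allylated before it cyclises. The allyl group must still be converted to prenyl. The C6 ketone problem is the same as in Alternative 1.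
- In its place the chosen route takes its absolute configuration from a well-understood enamine-catalysed annulation, carries both prenyl groups as such, and makes C6 nucleophilic instead of electrophilic.

**Alternative 3:** The bonds C1–C9 and C6–C7 are traced to a cyclobutane, leading back to the silyloxymethylene ketone A5, whose C5 arm is a β-keto ester.
- Forward step: irradiation gives a crossed [2+2] adduct between the excited C1=C7 enone and the enol C6=C9 (De Mayo reaction). Retro-aldol opening of the cyclobutanol at C6–C9 leaves the bicyclic keto ester A6 with the 2-methylpropanoyl group on C1.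
- For it: the triacyl-type bridgehead is made without any enolate attacking an acyl carbon, so the reversibility problem that shapes the chosen key step never arises; on this point it is stronger. A two-atom tether also favours the crossed mode.
- Against it: prenyl alkenes cannot be present during irradiation, so both are masked as acetals and need hydrolysis and olefination afterwards on a fragile polyketone. A6 has C7 at the alcohol level and C6 as CH–CO2Me. Hydroxylating C6 would bring oxygen in from the exo face, giving the wrong C6 configuration, because the group added last to C6 ends up exo. At least eight steps would follow the key step.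
- In its place the chosen route adds carbon last at C6 (oxygen first), needs four steps after ring closure, and uses no photochemistry.

Key step: step 10

Assumptions: 1 is taken to be a catalogue aldehyde; 25 is written as the open-chain Z-hydroxy-enone, although it may equilibrate with the lactol formed by the side-chain hydroxyl and C10; the carbinol centre made in step 5 (later C6) is carried as both epimers through step 10, with the 2R epimer drawn.

## Route

Step 1
Reactants: 1 5-methylhex-4-enal; 2 but-3-en-2-one
Product: 4 (4S)-4-(3-methylbut-2-en-1-yl)cyclohex-2-en-1-one, via Michael adduct 3 (not isolated)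
Conditions: (S)-2-[diphenyl(trimethylsilyloxy)methyl]pyrrolidine (10 mol%), ethyl 3,4-dihydroxybenzoate (20 mol%), neat, 4 °C; then LiOH (cat.), i-PrOH, 23 °C
Reagents that add atoms: none
Why: Enamine-catalysed Michael addition followed by intramolecular aldol condensation (Robinson-type annulation). The bulky group of the (S)-catalyst shields one face of the E-enamine, so 2 adds to the open face and fixes the prenyl-bearing centre (later C3) as S; the mild base closure should not enolise this centre appreciably.

Step 2
Reactants: 4 (4S)-4-(3-methylbut-2-en-1-yl)cyclohex-2-en-1-one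
Product: 5 trimethyl{[(3S,4S)-3-methyl-4-(3-methylbut-2-en-1-yl)cyclohex-1-en-1-yl]oxy}silane
Conditions: Me2CuLi (from CuI and MeLi), Me3SiCl, THF, −78 °C; Et3N
Reagents that add atoms: lithium dimethylcuprate, [Li+].C[Cu-]C; chlorotrimethylsilane, C[Si](C)(C)Cl
Why: Cuprate conjugate addition accelerated and trapped by Me3SiCl gives the regiodefined silyl enol ether. The methyl group should add anti to the neighbouring prenyl group, but this centre becomes sp2 again in step 3.

Step 3
Reactants: 5 trimethyl{[(3S,4S)-3-methyl-4-(3-methylbut-2-en-1-yl)cyclohex-1-en-1-yl]oxy}silane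
Product: 6 (4S)-3-methyl-4-(3-methylbut-2-en-1-yl)cyclohex-2-en-1-one
Conditions: Pd(OAc)2 (1.0 equiv), MeCN, 23 °C
Reagents that add atoms: none
Why: Saegusa–Ito oxidation: palladation of the silyl enol ether at the α-carbon and β-hydride loss from the methyl-bearing carbon return the enone, now β-methylated. The conditions are neutral, so the isolated alkene and the γ-stereocentre should be unaffected.

Step 4
Reactants: 6 (4S)-3-methyl-4-(3-methylbut-2-en-1-yl)cyclohex-2-en-1-one; 7 1-bromo-3-methylbut-2-ene
Product: 8 (4R,6R)-3-methyl-4,6-bis(3-methylbut-2-en-1-yl)cyclohex-2-en-1-one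
Conditions: LiN(i-Pr)2, THF, −78 °C; then 7, −78 to −20 °C
Reagents that add atoms: none
Why: Kinetic α′-deprotonation of the enone and SN2 alkylation of the enolate with the allylic bromide. The new centre (later C5) should form mainly trans to the C4 prenyl group, but either epimer serves because it is enolised again in step 5.

Step 5
Reactants: 8 (4R,6R)-3-methyl-4,6-bis(3-methylbut-2-en-1-yl)cyclohex-2-en-1-one; 9 methyl 2-oxoacetate
Product: 11 methyl (2R)-2-[(1S,5R)-4-methyl-1,5-bis(3-methylbut-2-en-1-yl)-2-oxocyclohex-3-en-1-yl]-2-[(triethylsilyl)oxy]acetate, via lithium aldolate 10 (not isolated)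
Conditions: LiN(i-Pr)2, THF, −78 °C; 9 (freshly distilled), −78 °C; then Et3SiOTf, −78 to −40 °C
Reagents that add atoms: triethylsilyl trifluoromethanesulfonate, CC[Si](CC)(CC)OS(=O)(=O)C(F)(F)F
Why: Aldol addition of the cross-conjugated α′-enolate to the highly electrophilic aldehyde creates quaternary C5, and the aldolate is silylated in the flask before it can revert. The aldehyde should enter anti to the prenyl group on the ring carbon two positions away (1,3-induction), placing the arm trans to that group as needed for ring closure. The carbinol centre should form as a mixture (2R drawn), which is harmless because it becomes an enolate carbon in step 13.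

Step 6
Reactants: 11 methyl (2R)-2-[(1S,5R)-4-methyl-1,5-bis(3-methylbut-2-en-1-yl)-2-oxocyclohex-3-en-1-yl]-2-[(triethylsilyl)oxy]acetate
Product: 12 methyl (2R)-2-[(1S,5R)-4,4-dimethyl-1,5-bis(3-methylbut-2-en-1-yl)-2-[(trimethylsilyl)oxy]cyclohex-2-en-1-yl]-2-[(triethylsilyl)oxy]acetate
Conditions: Me2CuLi (from CuI and MeLi), Me3SiCl, THF, −78 to −30 °C; Et3N
Reagents that add atoms: lithium dimethylcuprate, [Li+].C[Cu-]C; chlorotrimethylsilane, C[Si](C)(C)Cl
Why: A second Me3SiCl-accelerated cuprate conjugate addition completes the gem-dimethyl carbon C2 (no new stereocentre) and delivers the C8=C1 enol ether regiospecifically. Trapping the enolate on silicon at low temperature keeps it from attacking the ester arm and avoids any base at the ester α-hydrogen.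

Step 7
Reactants: 12 methyl (2R)-2-[(1S,5R)-4,4-dimethyl-1,5-bis(3-methylbut-2-en-1-yl)-2-[(trimethylsilyl)oxy]cyclohex-2-en-1-yl]-2-[(triethylsilyl)oxy]acetate; 13 2-methylpropanal
Product: 14 methyl (2R)-2-[(1S,5R)-3-(1-hydroxy-2-methylpropyl)-4,4-dimethyl-1,5-bis(3-methylbut-2-en-1-yl)-2-oxocyclohexyl]-2-[(triethylsilyl)oxy]acetate
Conditions: BF3·OEt2, CH2Cl2, −78 °C; aq. NaHCO3
Reagents that add atoms: none
Why: Mukaiyama aldol addition of the silyl enol ether carbon C1 to the boron-activated aldehyde; aldol additions tolerate a nucleophilic carbon next to a quaternary centre better than direct acylations. The two new centres should form as a mixture and are both removed in step 8 (oxidation and enolisation).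

Step 8
Reactants: 14 methyl (2R)-2-[(1S,5R)-3-(1-hydroxy-2-methylpropyl)-4,4-dimethyl-1,5-bis(3-methylbut-2-en-1-yl)-2-oxocyclohexyl]-2-[(triethylsilyl)oxy]acetate
Product: 15 methyl (2R)-2-[(1S,3S,5R)-4,4-dimethyl-1,5-bis(3-methylbut-2-en-1-yl)-3-(2-methylpropanoyl)-2-oxocyclohexyl]-2-[(triethylsilyl)oxy]acetate
Conditions: 1,1,1-triacetoxy-1,1-dihydro-1,2-benziodoxol-3(1H)-one (DMP), CH2Cl2, 0 to 23 °C
Reagents that add atoms: none
Why: Dess–Martin oxidation of the secondary alcohol gives the β-diketone, which should exist largely as its chelated enol (the drawn C1 configuration is therefore not fixed). The near-neutral conditions should leave the silyl ether, the ester and the alkenes intact.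

Step 9
Reactants: 15 methyl (2R)-2-[(1S,3S,5R)-4,4-dimethyl-1,5-bis(3-methylbut-2-en-1-yl)-3-(2-methylpropanoyl)-2-oxocyclohexyl]-2-[(triethylsilyl)oxy]acetate
Product: 16 (2R)-2-[(1S,3S,5R)-4,4-dimethyl-1,5-bis(3-methylbut-2-en-1-yl)-3-(2-methylpropanoyl)-2-oxocyclohexyl]-2-[(triethylsilyl)oxy]acetic acid
Conditions: Me3SnOH, 1,2-dichloroethane, 70 °C; brief wash with cold 0.05 M HCl
Reagents that add atoms: trimethyltin hydroxide, C[Sn](C)(C)O
Why: Ester hydrolysis by acyl–oxygen cleavage with Me3SnOH, a method that works on hindered methyl esters under near-neutral conditions. The silyl ether should survive, and the enolised β-diketone is not cleaved.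

Step 10
Reactants: 16 (2R)-2-[(1S,3S,5R)-4,4-dimethyl-1,5-bis(3-methylbut-2-en-1-yl)-3-(2-methylpropanoyl)-2-oxocyclohexyl]-2-[(triethylsilyl)oxy]acetic acid
Product: 18 (1R,3R,5S,6R)-2,2-dimethyl-3,5-bis(3-methylbut-2-en-1-yl)-1-(2-methylpropanoyl)-6-[(triethylsilyl)oxy]bicyclo[3.2.1]octane-7,8-dione, via acid chloride 17 (not isolated)
Conditions: 1-chloro-N,N,2-trimethylprop-1-en-1-amine (1.1 equiv), CH2Cl2, 0 °C; then MgBr2·OEt2 (2 equiv), i-Pr2NEt (3 equiv), CH2Cl2, −20 to 23 °C
Reagents that add atoms: none
Why: The α-chloroenamine converts the acid into acid chloride 17 without liberating acid; MgBr2 and the amine then turn the enolised β-diketone into its magnesium chelate, whose central carbon C1 adds to the acyl chloride carbon C7, and loss of chloride gives the triketone (intramolecular Claisen-type C-acylation). The closest known reaction type is the magnesium-mediated C-acylation of 1,3-dicarbonyl compounds with acid chlorides, together with the acid-chloride closures onto enol carbons that build bridged polyketone cores (Effenberger-type cyclisation). The five-membered ring C1–C8–C5–C6–C7 closes in the 5-(enolexo)-exo-trig mode: the delocalised enolate reacts through its C1=C9 form, so the enolate double bond lies outside the new ring and C7=O is exo to it. An ester at C7 would not serve, because the nucleophile is a stabilised diketonate and the product, with no hydrogen on C1, is itself an acyl donor, so a liberated alkoxide would re-add at C7 and reopen the ring, whereas chloride cannot. C1 is the only new stereocentre and is fixed by the tether: C7 hangs from the lower face of C5 and can bond only to the same face of C1, so the configuration of C1 follows from that of C5. The selectivity needed is C- over O-acylation; the substrate secures it because a ring flip would set the C3 and C5 prenyl groups 1,3-diaxial, so the arm stays axial with C7 held over C1 and perpendicular to the plane containing the enolate oxygen on C8, from where a five-membered enol lactone cannot close, and magnesium ties up both oxygens in the chelate. C6 is not touched (retention gives the silyloxy group endo), and its epimer should cyclise in the same way.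

Step 11
Reactants: 19 2-methylbut-3-yn-2-ol
Product: 20 triethyl[(2-methylbut-3-yn-2-yl)oxy]silane
Conditions: Et3SiCl, imidazole, DMF, 23 °C
Reagents that add atoms: chlorotriethylsilane, CC[Si](Cl)(CC)CC
Why: Imidazole-promoted silylation of the tertiary alcohol (silyl ether formation); the terminal alkyne does not react.

Step 12
Reactants: 20 triethyl[(2-methylbut-3-yn-2-yl)oxy]silane
Product: 21 4-methyl-4-[(triethylsilyl)oxy]pent-2-ynal
Conditions: n-BuLi, THF, −78 °C; DMF, −78 to 0 °C; poured into 10% aq. KH2PO4
Reagents that add atoms: N,N-dimethylformamide, CN(C)C=O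
Why: Deprotonation of the terminal alkyne and formylation of the lithium acetylide with DMF. Inverse quench into phosphate buffer hydrolyses the hemiaminal and keeps the liberated amine from adding to the ynal.

Step 13
Reactants: 18 (1R,3R,5S,6R)-2,2-dimethyl-3,5-bis(3-methylbut-2-en-1-yl)-1-(2-methylpropanoyl)-6-[(triethylsilyl)oxy]bicyclo[3.2.1]octane-7,8-dione; 21 4-methyl-4-[(triethylsilyl)oxy]pent-2-ynal
Product: 22 (1R,3R,5S,6S)-6-{1-hydroxy-4-methyl-4-[(triethylsilyl)oxy]pent-2-yn-1-yl}-2,2-dimethyl-3,5-bis(3-methylbut-2-en-1-yl)-1-(2-methylpropanoyl)-6-[(triethylsilyl)oxy]bicyclo[3.2.1]octane-7,8-dione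
Conditions: LiN(SiMe3)2, THF, −78 °C; 21, −78 °C; AcOH, −78 °C
Reagents that add atoms: none
Why: Aldol addition of the C6 lithium enolate (C6=C7 in the two-carbon bridge) to the non-enolisable ynal; the other α-hydrogen, on the 2-methylpropanoyl group, should stay because its enolate would suffer allylic strain against the quaternary bridgehead. The aldehyde should approach from the exo face (side of C8), since the endo face is screened by the C2–C4 bridge and the axial C3 hydrogen, so C10 ends up exo and the oxygen endo, which is the C6 configuration of 25. The carbinol centre should form as a mixture and is removed in step 14.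

Step 14
Reactants: 22 (1R,3R,5S,6S)-6-{1-hydroxy-4-methyl-4-[(triethylsilyl)oxy]pent-2-yn-1-yl}-2,2-dimethyl-3,5-bis(3-methylbut-2-en-1-yl)-1-(2-methylpropanoyl)-6-[(triethylsilyl)oxy]bicyclo[3.2.1]octane-7,8-dione
Product: 23 (1R,3R,5S,6S)-2,2-dimethyl-3,5-bis(3-methylbut-2-en-1-yl)-6-{4-methyl-4-[(triethylsilyl)oxy]pent-2-ynoyl}-1-(2-methylpropanoyl)-6-[(triethylsilyl)oxy]bicyclo[3.2.1]octane-7,8-dione
Conditions: 1,1,1-triacetoxy-1,1-dihydro-1,2-benziodoxol-3(1H)-one (DMP), CH2Cl2, 0 to 23 °C
Reagents that add atoms: none
Why: Dess–Martin oxidation of the propargylic alcohol to the ynone. It involves neither base nor nucleophile, so the tricarbonyl unit and the new 1,3-diketone at C6 should not undergo retro-Claisen cleavage.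

Step 15
Reactants: 23 (1R,3R,5S,6S)-2,2-dimethyl-3,5-bis(3-methylbut-2-en-1-yl)-6-{4-methyl-4-[(triethylsilyl)oxy]pent-2-ynoyl}-1-(2-methylpropanoyl)-6-[(triethylsilyl)oxy]bicyclo[3.2.1]octane-7,8-dione
Product: 24 (1R,3R,5S,6S)-2,2-dimethyl-3,5-bis(3-methylbut-2-en-1-yl)-6-{(2Z)-4-methyl-4-[(triethylsilyl)oxy]pent-2-enoyl}-1-(2-methylpropanoyl)-6-[(triethylsilyl)oxy]bicyclo[3.2.1]octane-7,8-dione
Conditions: H2 (1 atm), Pd/CaCO3 poisoned with Pb(OAc)2, quinoline, EtOAc, 0 °C
Reagents that add atoms: none
Why: Lindlar semihydrogenation: syn delivery of hydrogen to the alkyne on the poisoned palladium surface gives the Z-enone. The trisubstituted prenyl alkenes should not be reduced on this catalyst, and the silyl ether keeps the γ-oxygen from closing onto C10.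

Step 16
Reactants: 24 (1R,3R,5S,6S)-2,2-dimethyl-3,5-bis(3-methylbut-2-en-1-yl)-6-{(2Z)-4-methyl-4-[(triethylsilyl)oxy]pent-2-enoyl}-1-(2-methylpropanoyl)-6-[(triethylsilyl)oxy]bicyclo[3.2.1]octane-7,8-dione
Product: 25 (1R,3R,5S,6S)-6-hydroxy-6-[(2Z)-4-hydroxy-4-methylpent-2-enoyl]-2,2-dimethyl-3,5-bis(3-methylbut-2-en-1-yl)-1-(2-methylpropanoyl)bicyclo[3.2.1]octane-7,8-dione
Conditions: HF·pyridine, pyridine, THF, 0 to 23 °C
Reagents that add atoms: none
Why: Fluoride-mediated cleavage of both triethylsilyl ethers, driven by Si–F bond formation. The pyridine-buffered medium is neither basic enough for retro-Claisen or α-ketol rearrangement nor acidic enough to isomerise the Z-enone or attack the prenyl alkenes.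

## Compound list

1 | 5-methylhex-4-enal | CC(C)=CCCC=O | starting material
2 | but-3-en-2-one | CC(=O)C=C | starting material
3 | (2S)-5-methyl-2-(3-oxobutyl)hex-4-enal | CC(C)=CC[C@@H](C=O)CCC(C)=O | intermediate (not isolated)
4 | (4S)-4-(3-methylbut-2-en-1-yl)cyclohex-2-en-1-one | CC(C)=CC[C@@H]1CCC(=O)C=C1 | intermediate
5 | trimethyl{[(3S,4S)-3-methyl-4-(3-methylbut-2-en-1-yl)cyclohex-1-en-1-yl]oxy}silane | CC(C)=CC[C@@H]1CCC(O[Si](C)(C)C)=C[C@H]1C | intermediate
6 | (4S)-3-methyl-4-(3-methylbut-2-en-1-yl)cyclohex-2-en-1-one | CC(C)=CC[C@@H]1CCC(=O)C=C1C | intermediate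
7 | 1-bromo-3-methylbut-2-ene (prenyl bromide) | CC(C)=CCBr | starting material
8 | (4R,6R)-3-methyl-4,6-bis(3-methylbut-2-en-1-yl)cyclohex-2-en-1-one (trans epimer drawn; the C6 epimer is equally usable) | CC(C)=CC[C@@H]1C[C@@H](CC=C(C)C)C(=O)C=C1C | intermediate
9 | methyl 2-oxoacetate (methyl glyoxylate) | COC(=O)C=O | starting material
10 | lithium (1R)-2-methoxy-1-[(1S,5R)-4-methyl-1,5-bis(3-methylbut-2-en-1-yl)-2-oxocyclohex-3-en-1-yl]-2-oxoethan-1-olate | CC(C)=CC[C@@H]1C[C@]([C@@H]([O-])C(=O)OC)(CC=C(C)C)C(=O)C=C1C.[Li+] | intermediate (not isolated)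
11 | methyl (2R)-2-[(1S,5R)-4-methyl-1,5-bis(3-methylbut-2-en-1-yl)-2-oxocyclohex-3-en-1-yl]-2-[(triethylsilyl)oxy]acetate (2R epimer drawn) | CC(C)=CC[C@@H]1C[C@]([C@@H](O[Si](CC)(CC)CC)C(=O)OC)(CC=C(C)C)C(=O)C=C1C | intermediate
12 | methyl (2R)-2-[(1S,5R)-4,4-dimethyl-1,5-bis(3-methylbut-2-en-1-yl)-2-[(trimethylsilyl)oxy]cyclohex-2-en-1-yl]-2-[(triethylsilyl)oxy]acetate | CC(C)=CC[C@@H]1C[C@]([C@@H](O[Si](CC)(CC)CC)C(=O)OC)(CC=C(C)C)C(O[Si](C)(C)C)=CC1(C)C | intermediate
13 | 2-methylpropanal | CC(C)C=O | starting material
14 | methyl (2R)-2-[(1S,5R)-3-(1-hydroxy-2-methylpropyl)-4,4-dimethyl-1,5-bis(3-methylbut-2-en-1-yl)-2-oxocyclohexyl]-2-[(triethylsilyl)oxy]acetate (mixture at ring C3 and at the new carbinol) | CC(C)=CC[C@@H]1C[C@]([C@@H](O[Si](CC)(CC)CC)C(=O)OC)(CC=C(C)C)C(=O)C(C(O)C(C)C)C1(C)C | intermediate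
15 | methyl (2R)-2-[(1S,3S,5R)-4,4-dimethyl-1,5-bis(3-methylbut-2-en-1-yl)-3-(2-methylpropanoyl)-2-oxocyclohexyl]-2-[(triethylsilyl)oxy]acetate (ring C3 enolisable) | CC(C)=CC[C@@H]1C[C@]([C@@H](O[Si](CC)(CC)CC)C(=O)OC)(CC=C(C)C)C(=O)[C@H](C(=O)C(C)C)C1(C)C | intermediate
16 | (2R)-2-[(1S,3S,5R)-4,4-dimethyl-1,5-bis(3-methylbut-2-en-1-yl)-3-(2-methylpropanoyl)-2-oxocyclohexyl]-2-[(triethylsilyl)oxy]acetic acid | CC(C)=CC[C@@H]1C[C@]([C@@H](O[Si](CC)(CC)CC)C(=O)O)(CC=C(C)C)C(=O)[C@H](C(=O)C(C)C)C1(C)C | intermediate
17 | (2R)-2-[(1S,3S,5R)-4,4-dimethyl-1,5-bis(3-methylbut-2-en-1-yl)-3-(2-methylpropanoyl)-2-oxocyclohexyl]-2-[(triethylsilyl)oxy]acetyl chloride | CC(C)=CC[C@@H]1C[C@]([C@@H](O[Si](CC)(CC)CC)C(Cl)=O)(CC=C(C)C)C(=O)[C@H](C(=O)C(C)C)C1(C)C | intermediate (not isolated)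
18 | (1R,3R,5S,6R)-2,2-dimethyl-3,5-bis(3-methylbut-2-en-1-yl)-1-(2-methylpropanoyl)-6-[(triethylsilyl)oxy]bicyclo[3.2.1]octane-7,8-dione (silyloxy group endo) | CC(C)=CC[C@@H]1C[C@]2(CC=C(C)C)C(=O)[C@@](C(=O)C(C)C)(C(=O)[C@@H]2O[Si](CC)(CC)CC)C1(C)C | intermediate
19 | 2-methylbut-3-yn-2-ol | CC(C)(O)C#C | starting material
20 | triethyl[(2-methylbut-3-yn-2-yl)oxy]silane | CC(C)(C#C)O[Si](CC)(CC)CC | intermediate
21 | 4-methyl-4-[(triethylsilyl)oxy]pent-2-ynal | CC(C)(C#CC=O)O[Si](CC)(CC)CC | intermediate
22 | (1R,3R,5S,6S)-6-{1-hydroxy-4-methyl-4-[(triethylsilyl)oxy]pent-2-yn-1-yl}-2,2-dimethyl-3,5-bis(3-methylbut-2-en-1-yl)-1-(2-methylpropanoyl)-6-[(triethylsilyl)oxy]bicyclo[3.2.1]octane-7,8-dione (carbinol epimers) | CC(C)=CC[C@@H]1C[C@]2(CC=C(C)C)C(=O)[C@@](C(=O)C(C)C)(C(=O)[C@@]2(O[Si](CC)(CC)CC)C(O)C#CC(C)(C)O[Si](CC)(CC)CC)C1(C)C | intermediate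
23 | (1R,3R,5S,6S)-2,2-dimethyl-3,5-bis(3-methylbut-2-en-1-yl)-6-{4-methyl-4-[(triethylsilyl)oxy]pent-2-ynoyl}-1-(2-methylpropanoyl)-6-[(triethylsilyl)oxy]bicyclo[3.2.1]octane-7,8-dione | CC(C)=CC[C@@H]1C[C@]2(CC=C(C)C)C(=O)[C@@](C(=O)C(C)C)(C(=O)[C@@]2(O[Si](CC)(CC)CC)C(=O)C#CC(C)(C)O[Si](CC)(CC)CC)C1(C)C | intermediate
24 | (1R,3R,5S,6S)-2,2-dimethyl-3,5-bis(3-methylbut-2-en-1-yl)-6-{(2Z)-4-methyl-4-[(triethylsilyl)oxy]pent-2-enoyl}-1-(2-methylpropanoyl)-6-[(triethylsilyl)oxy]bicyclo[3.2.1]octane-7,8-dione | CC(C)=CC[C@@H]1C[C@]2(CC=C(C)C)C(=O)[C@@](C(=O)C(C)C)(C(=O)[C@@]2(O[Si](CC)(CC)CC)C(=O)/C=C\C(C)(C)O[Si](CC)(CC)CC)C1(C)C | intermediate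
25 | (1R,3R,5S,6S)-6-hydroxy-6-[(2Z)-4-hydroxy-4-methylpent-2-enoyl]-2,2-dimethyl-3,5-bis(3-methylbut-2-en-1-yl)-1-(2-methylpropanoyl)bicyclo[3.2.1]octane-7,8-dione | CC(C)=CC[C@@H]1C[C@]2(CC=C(C)C)C(=O)[C@@](C(=O)C(C)C)(C(=O)[C@@]2(O)C(=O)/C=C\C(C)(C)O)C1(C)C | target

## Step count and least certain steps

Total: 16 steps. Longest linear sequence: 14 steps (steps 1–10 and 13–16, from 1); steps 11 and 12 are the two-step branch to 21.

**Step 10 (key step).** The likely failures are acylation through the exocyclic enolate oxygen on C9, dehydrochlorination of the acid chloride to a silyloxyketene before C1 attacks, or simply slow bond formation at a carbon flanked by the gem-dimethyl centre. All follow from the low nucleophilicity and crowding of a diketonate carbon.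
Fallback: the route leaves at 16. Silylation of both acidic hydroxyls (Me3SiCl, Et3N) should give the silyl ester and silyl enol ether trimethylsilyl (2R)-2-[(1S,5R)-4,4-dimethyl-1,5-bis(3-methylbut-2-en-1-yl)-3-{2-methyl-1-[(trimethylsilyl)oxy]propylidene}-2-oxocyclohexyl]-2-[(triethylsilyl)oxy]acetate F1. Oxalyl chloride with a trace of DMF then converts the silyl ester into the acid chloride of that silyl enol ether F2 under neutral conditions. TiCl4 at −78 °C should promote attack of the enol ether carbon C1 on the acid chloride (Mukaiyama-type acylation, as in the Effenberger cyclisation), with oxygen blocked by silicon. Loss of Me3SiCl returns the route to 18.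

**Step 5.** Facial selectivity at C5 may be poor, the aldolate may revert before it is silylated, or deprotonation may occur at the γ-position instead of α′. The enolate carbon is fully substituted and the ring is flattened, so the bias from the C3 prenyl group is only a 1,3-effect.
Fallback: from 8, LiN(i-Pr)2 and Me3SiCl should give the silyl dienol ether trimethyl{[(4R)-5-methyl-2,4-bis(3-methylbut-2-en-1-yl)cyclohexa-1,5-dien-1-yl]oxy}silane F3. A Mukaiyama aldol addition of F3 to 9 with Sc(OTf)3 (open transition state, irreversible silyl transfer) should give, after work-up, the hydroxy ester methyl (2R)-2-hydroxy-2-[(1S,5R)-4-methyl-1,5-bis(3-methylbut-2-en-1-yl)-2-oxocyclohex-3-en-1-yl]acetate F4. Silylation with Et3SiOTf and 2,6-lutidine rejoins the route at 11.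

**Step 6.** Conjugate addition may be slow, with competing carbonyl addition or attack on the ester, because the β,β-disubstituted enone sits between a tertiary centre and the new quaternary centre.
Fallback: the methyl group is added before C5 is quaternary. From 8, Me2CuLi and Me3SiCl should give trimethyl{[(4R,6R)-3,3-dimethyl-4,6-bis(3-methylbut-2-en-1-yl)cyclohex-1-en-1-yl]oxy}silane F5. Mukaiyama aldol addition to 13 should give (4R,6R)-2-(1-hydroxy-2-methylpropyl)-3,3-dimethyl-4,6-bis(3-methylbut-2-en-1-yl)cyclohexan-1-one F6, and Dess–Martin oxidation the β-diketone (4R,6R)-3,3-dimethyl-4,6-bis(3-methylbut-2-en-1-yl)-2-(2-methylpropanoyl)cyclohexan-1-one F7. The dianion of F7 (two equivalents of LiN(i-Pr)2) is then added to 9 at C5 by axial attack on the chair enolate and the aldolate silylated with Et3SiOTf, rejoining the route at 15. This order accepts a regiochemical risk in the second deprotonation, which is why it is not the first choice.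

**Step 13.** The crowded tertiary aldolate may revert, the silyl group may migrate between the two cis oxygens of the enediolate, or deprotonation may be slow for the C6 epimer whose hydrogen is endo.
Fallback: an irreversible C-acylation replaces aldol and oxidation. From 20, lithiation and carboxylation with CO2 should give 4-methyl-4-[(triethylsilyl)oxy]pent-2-ynoic acid F8, which is converted (1H-benzotriazole, dicyclohexylcarbodiimide) into the acyl benzotriazole 1-(1H-benzotriazol-1-yl)-4-methyl-4-[(triethylsilyl)oxy]pent-2-yn-1-one F9. The lithium enolate of 18 is acylated at carbon with F9, which rejoins the route at 23 without passing through 22.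

**Step 15.** Over-reduction of the activated alkyne or Z-to-E isomerisation on the catalyst is possible, because the ynone and the enone formed from it are both strongly activated.
Fallback: the order is changed. From 22, semihydrogenation of the less activated propargylic alcohol over Pd/CaCO3 poisoned with Pb(OAc)2 should give the Z-allylic alcohol (1R,3R,5S,6S)-6-{(2Z)-1-hydroxy-4-methyl-4-[(triethylsilyl)oxy]pent-2-en-1-yl}-2,2-dimethyl-3,5-bis(3-methylbut-2-en-1-yl)-1-(2-methylpropanoyl)-6-[(triethylsilyl)oxy]bicyclo[3.2.1]octane-7,8-dione F10. Dess–Martin oxidation of F10 rejoins the route at 24.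

## Further compounds

F1 | step 10 | trimethylsilyl (2R)-2-[(1S,5R)-4,4-dimethyl-1,5-bis(3-methylbut-2-en-1-yl)-3-{2-methyl-1-[(trimethylsilyl)oxy]propylidene}-2-oxocyclohexyl]-2-[(triethylsilyl)oxy]acetate (enol ether geometry not defined) | CC(C)=CC[C@@H]1C[C@]([C@@H](O[Si](CC)(CC)CC)C(=O)O[Si](C)(C)C)(CC=C(C)C)C(=O)C(=C(O[Si](C)(C)C)C(C)C)C1(C)C
F2 | step 10 | (2R)-2-[(1S,5R)-4,4-dimethyl-1,5-bis(3-methylbut-2-en-1-yl)-3-{2-methyl-1-[(trimethylsilyl)oxy]propylidene}-2-oxocyclohexyl]-2-[(triethylsilyl)oxy]acetyl chloride (enol ether geometry not defined) | CC(C)=CC[C@@H]1C[C@]([C@@H](O[Si](CC)(CC)CC)C(Cl)=O)(CC=C(C)C)C(=O)C(=C(O[Si](C)(C)C)C(C)C)C1(C)C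
F3 | step 5 | trimethyl{[(4R)-5-methyl-2,4-bis(3-methylbut-2-en-1-yl)cyclohexa-1,5-dien-1-yl]oxy}silane | CC(C)=CC[C@@H]1CC(CC=C(C)C)=C(O[Si](C)(C)C)C=C1C
F4 | step 5 | methyl (2R)-2-hydroxy-2-[(1S,5R)-4-methyl-1,5-bis(3-methylbut-2-en-1-yl)-2-oxocyclohex-3-en-1-yl]acetate | CC(C)=CC[C@@H]1C[C@]([C@@H](O)C(=O)OC)(CC=C(C)C)C(=O)C=C1C
F5 | step 6 | trimethyl{[(4R,6R)-3,3-dimethyl-4,6-bis(3-methylbut-2-en-1-yl)cyclohex-1-en-1-yl]oxy}silane | CC(C)=CC[C@@H]1C[C@@H](CC=C(C)C)C(O[Si](C)(C)C)=CC1(C)C
F6 | step 6 | (4R,6R)-2-(1-hydroxy-2-methylpropyl)-3,3-dimethyl-4,6-bis(3-methylbut-2-en-1-yl)cyclohexan-1-one (mixture at C2 and at the carbinol) | CC(C)=CC[C@@H]1C[C@@H](CC=C(C)C)C(=O)C(C(O)C(C)C)C1(C)C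
F7 | step 6 | (4R,6R)-3,3-dimethyl-4,6-bis(3-methylbut-2-en-1-yl)-2-(2-methylpropanoyl)cyclohexan-1-one (C2 enolisable) | CC(C)=CC[C@@H]1C[C@@H](CC=C(C)C)C(=O)C(C(=O)C(C)C)C1(C)C
F8 | step 13 | 4-methyl-4-[(triethylsilyl)oxy]pent-2-ynoic acid | CC(C)(C#CC(=O)O)O[Si](CC)(CC)CC
F9 | step 13 | 1-(1H-benzotriazol-1-yl)-4-methyl-4-[(triethylsilyl)oxy]pent-2-yn-1-one | CC(C)(C#CC(=O)n1nnc2ccccc12)O[Si](CC)(CC)CC
F10 | step 15 | (1R,3R,5S,6S)-6-{(2Z)-1-hydroxy-4-methyl-4-[(triethylsilyl)oxy]pent-2-en-1-yl}-2,2-dimethyl-3,5-bis(3-methylbut-2-en-1-yl)-1-(2-methylpropanoyl)-6-[(triethylsilyl)oxy]bicyclo[3.2.1]octane-7,8-dione (carbinol epimers) | CC(C)=CC[C@@H]1C[C@]2(CC=C(C)C)C(=O)[C@@](C(=O)C(C)C)(C(=O)[C@@]2(O[Si](CC)(CC)CC)C(O)/C=C\C(C)(C)O[Si](CC)(CC)CC)C1(C)C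
A1 | alternative 1 | cohulupone, 4-hydroxy-2,2-bis(3-methylbut-2-en-1-yl)-5-(2-methylpropanoyl)cyclopent-4-ene-1,3-dione | CC(C)C(=O)C1=C(O)C(=O)C(CC=C(C)C)(CC=C(C)C)C1=O
A2 | alternative 1 | (1R,3R,5R)-2,2-dimethyl-5-(3-methylbut-2-en-1-yl)-1-(2-methylpropanoyl)-3-(phenylselanyl)bicyclo[3.2.1]octane-6,7,8-trione | c3ccccc3[Se][C@@H]1C[C@]2(CC=C(C)C)C(=O)[C@@](C(=O)C(C)C)(C(=O)C2=O)C1(C)C
A3 | alternative 2 | (3S)-5-bromo-3-(2-methylbut-3-en-2-yl)-5-(3-methylbut-2-en-1-yl)-3-(2-methylpropanoyl)cyclopentane-1,2,4-trione (C5 either configuration) | C=CC(C)(C)[C@@]1(C(=O)C(C)C)C(=O)C(Br)(CC=C(C)C)C(=O)C1=O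
A4 | alternative 2 | (1R,3R,5R)-2,2-dimethyl-5-(3-methylbut-2-en-1-yl)-1-(2-methylpropanoyl)-3-(prop-2-en-1-yl)bicyclo[3.2.1]octane-6,7,8-trione | C=CC[C@@H]1C[C@]2(CC=C(C)C)C(=O)[C@@](C(=O)C(C)C)(C(=O)C2=O)C1(C)C
A5 | alternative 3 | methyl 2-[3-{[(tert-butyldimethylsilyl)oxy]methylidene}-1,5-bis(2,2-dimethoxyethyl)-4,4-dimethyl-2-oxocyclohexyl]-4-methyl-3-oxopentanoate (ring stereocentres as in A6) | COC(OC)C[C@@H]1C[C@@](CC(OC)OC)(C(C(=O)OC)C(=O)C(C)C)C(=O)C(=CO[Si](C)(C)C(C)(C)C)C1(C)C
A6 | alternative 3 | methyl 7-[(tert-butyldimethylsilyl)oxy]-3,5-bis(2,2-dimethoxyethyl)-2,2-dimethyl-1-(2-methylpropanoyl)-8-oxobicyclo[3.2.1]octane-6-carboxylate (configuration as in the SMILES) | COC(OC)C[C@@H]1C[C@]2(CC(OC)OC)C(=O)[C@@](C(=O)C(C)C)([C@@H](O[Si](C)(C)C(C)(C)C)[C@H]2C(=O)OC)C1(C)C
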